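## Retrosynthetic overview

- Feature: ring A carries oxygen on three adjacent carbons (C5, C6, C7) and C8 is CH. This is a 1,2,3-trioxygenated four-carbon unit C5–C8 sitting on the C4a–C8a edge of ring C.
- Key disconnection: C4a–C5 and C8–C8a. A 1,2-dimethoxy-1,3-bis(silyloxy)butadiene is annulated in a [4+2] sense onto the C4a=C8a bond of an (S)-5-bromo-2-aryl-2,3-dihydropyran-4-one, and loss of HBr and methanol aromatises ring A.
- The ketene-acetal carbon of the diene (one OMe, one OSiMe3) is expected to emerge as the carbonyl-chelated C5 phenol, as mixed acetals of this kind do with haloquinones, so the annulation product is the 5,7-diphenol. Both phenols are methylated while C4 is held as the alcohol (reduce, methylate, re-oxidise), where base meets no chelate and cannot open ring C.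
- Bromo-pyranone: asymmetric hetero-Diels–Alder reaction of 3,4-dimethoxybenzaldehyde sets C2, then α-bromination. Diene: methyl methoxyacetate, C-acetylation, two O-silylations.
- Ring order: ring B is bought, ring C is made in step 1, ring A in step 6.

Key step: step 6

Assumption: (S)-1,1′-bi-2-naphthol is taken as the ligand antipode that directs the diene to the Si face of the aldehyde and so gives (2S)-4; the sense would be confirmed on the first run (chiral HPLC) and the (R)-ligand used if it proved opposite.

## Route

Step 1
Reactants: 1 3,4-dimethoxybenzaldehyde; 2 (E)-1-methoxy-3-(trimethylsilyloxy)buta-1,3-diene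
Product: 4 (2S)-2-(3,4-dimethoxyphenyl)-2,3-dihydro-4H-pyran-4-one, via silyl aldol adduct 3 (not isolated)
Conditions: Ti(OiPr)4 (10 mol%), (S)-1,1′-bi-2-naphthol (20 mol%), 4 Å molecular sieves, Et2O, −20 °C; then CF3CO2H, CH2Cl2, 0 °C
Reagents that add atoms: none
Why: Binaphthol–titanium catalysed asymmetric hetero-Diels–Alder reaction, which runs as a Mukaiyama aldol addition followed by acid-promoted cyclisation with loss of methanol; the chiral titanium binaphtholate bound to the aldehyde exposes its Si face to the diene and thereby sets C2 as S.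

Step 2
Reactants: 4 (2S)-2-(3,4-dimethoxyphenyl)-2,3-dihydro-4H-pyran-4-one
Product: 5 (2S)-5-bromo-2-(3,4-dimethoxyphenyl)-2,3-dihydro-4H-pyran-4-one
Conditions: N-bromosuccinimide (1.05 equiv), CH2Cl2, 0 °C, dark
Reagents that add atoms: N-bromosuccinimide, O=C1CCC(=O)N1Br
Why: Electrophilic α-bromination of a vinylogous ester (bromine adds to the nucleophilic C5 and the oxocarbenium ion loses H5), which should outpace bromination of the dimethoxyphenyl ring at low temperature and does not touch C2.

Step 3
Reactants: 6 methyl methoxyacetate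
Product: 7 methyl 2-methoxy-3-oxobutanoate
Conditions: LiN(iPr)2 (1.1 equiv), THF, −78 °C; MeC(O)N(OMe)Me, −78 to 0 °C; aq. HCl work-up
Reagents that add atoms: N-methoxy-N-methylacetamide, CC(=O)N(C)OC
Why: Crossed Claisen-type C-acylation of an ester lithium enolate by a Weinreb amide, whose chelated tetrahedral adduct survives until work-up and so prevents proton exchange and double acylation.

Step 4
Reactants: 7 methyl 2-methoxy-3-oxobutanoate
Product: 8 methyl 2-methoxy-3-(trimethylsilyloxy)but-2-enoate
Conditions: Me3SiCl, Et3N, hexane, rt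
Reagents that add atoms: chlorotrimethylsilane, C[Si](C)(C)Cl
Why: Silyl enol ether formation from a β-keto ester under equilibrating amine conditions, which places the double bond between C2 and C3 in conjugation with the ester.

Step 5
Reactants: 8 methyl 2-methoxy-3-(trimethylsilyloxy)but-2-enoate
Product: 9 (1E)-1,2-dimethoxy-1,3-bis(trimethylsilyloxy)buta-1,3-diene
Conditions: LiN(iPr)2, THF, −78 °C; Me3SiCl, −78 to 0 °C; filtered under argon, used crude
Reagents that add atoms: chlorotrimethylsilane, C[Si](C)(C)Cl
Why: γ-Deprotonation of the β-silyloxy enoate to the extended enolate and O-silylation at the ester oxygen, the standard synthesis of 1-alkoxy-1,3-bis(silyloxy)buta-1,3-dienes.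

Step 6
Reactants: 5 (2S)-5-bromo-2-(3,4-dimethoxyphenyl)-2,3-dihydro-4H-pyran-4-one; 9 (1E)-1,2-dimethoxy-1,3-bis(trimethylsilyloxy)buta-1,3-diene
Product: 12 (2S)-2-(3,4-dimethoxyphenyl)-5,7-dihydroxy-6-methoxy-2,3-dihydro-4H-chromen-4-one, via bromo ketal cycloadduct 10 (not isolated), via aryl bis-silyl ether 11 (not isolated)
Conditions: 9 (1.4 equiv), Me3SiOTf (0.2 equiv), 2,6-lutidine (3 equiv), CH2Cl2, −78 to −30 °C; then Me3SiOTf (1.1 equiv), −30 to 0 °C; then 1 M HCl, THF–MeOH, 0 °C
Reagents that add atoms: none
Why: Proposed new method: Me3SiOTf silylates the C4 carbonyl of 5 to an oxocarbenium ion, the CH2 terminus of 9 adds to C8a (Mukaiyama–Michael addition, the known mode of addition to dihydropyranones), and the resulting α-bromo silyl enol ether closes from C4a onto the silylated ester carbon C5, so that the two new bonds C8–C8a and C4a–C5 are those of an asynchronous [4+2] cycloaddition and give 10. Stoichiometric Me3SiOTf and 2,6-lutidine then ionise the C5 mixed ketal with loss of MeOSiMe3, H8 is removed to give a 5,7-bis(silyloxy)cyclohexa-1,3-diene, and the now allylic C4a bromide leaves together with H8a, the gain of aromaticity driving this elimination even from a cis ring fusion, before aqueous acid cleaves the two aryl silyl ethers of 11. The closest known reactions are the cycloaddition–elimination benzannulations of vinylketene acetals and 1,3-bis(silyloxy)dienes with bromoquinones and the Diels–Alder and dehydrobromination use of 2-bromocycloalkenones, and as in the quinone series the methyl silyl ketene-acetal carbon is expected to emerge as the free, carbonyl-chelated C5 phenol and not as a methyl ether. Ring A is the only ring closed (intermolecular C8–C8a bond, then 6-(enolexo)-exo-trig closure of C4a onto C5), the three transient centres of 10 (C4a, C5, C8a) need no control because all become sp2, and C2 lies outside the reacting π system and is protected by the cold, weakly basic medium (no enolisation toward C3, no ionisation of the benzylic C2–O1 bond). The selectivity needed is regiochemical and is secured by pairing the most nucleophilic diene carbon (CH2) with the electrophilic β-carbon C8a of the bromo-enone, so that the diene oxygens fall on C7, C6 and C5 and C8 stays CH, with bromine marking C4a for the loss of HBr.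

Step 7
Reactants: 12 (2S)-2-(3,4-dimethoxyphenyl)-5,7-dihydroxy-6-methoxy-2,3-dihydro-4H-chromen-4-one
Product: 13 (2S,4S)-2-(3,4-dimethoxyphenyl)-6-methoxy-3,4-dihydro-2H-chromene-4,5,7-triol
Conditions: NaBH4, MeOH–THF, 0 °C to rt; pH 7 phosphate buffer work-up
Reagents that add atoms: none
Why: Borohydride 1,2-reduction of the aryl ketone, in which hydride adds axially to the half-chair that has the C2 aryl group equatorial, so the new C4 centre is set cis to the aryl group (4S); this centre is removed again in step 9.

Step 8
Reactants: 13 (2S,4S)-2-(3,4-dimethoxyphenyl)-6-methoxy-3,4-dihydro-2H-chromene-4,5,7-triol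
Product: 14 (2S,4S)-2-(3,4-dimethoxyphenyl)-5,6,7-trimethoxy-3,4-dihydro-2H-chromen-4-ol
Conditions: MeI, K2CO3, acetone, rt
Reagents that add atoms: iodomethane, CI
Why: Williamson O-methylation of the two phenoxides: with C4 reduced the C5 hydroxyl is no longer locked in a hydrogen bond to a carbonyl and no enolisable ketone is present, so carbonate cannot trigger the retro-oxa-Michael opening of ring C that would scramble C2, and the secondary alcohol is not alkylated under these conditions.

Step 9
Reactants: 14 (2S,4S)-2-(3,4-dimethoxyphenyl)-5,6,7-trimethoxy-3,4-dihydro-2H-chromen-4-ol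
Product: 15 (2S)-2-(3,4-dimethoxyphenyl)-5,6,7-trimethoxy-2,3-dihydro-4H-chromen-4-one
Conditions: Dess–Martin periodinane, NaHCO3, CH2Cl2, 0 °C to rt
Reagents that add atoms: none
Why: Dess–Martin oxidation of the benzylic secondary alcohol back to the ketone under buffered, near-neutral conditions that neither enolise C3 nor ionise the benzylic positions, so C2 stays S.

## Compound list

1 | 3,4-dimethoxybenzaldehyde | COc1ccc(C=O)cc1OC | starting material
2 | (E)-1-methoxy-3-(trimethylsilyloxy)buta-1,3-diene | CO/C=C/C(=C)O[Si](C)(C)C | starting material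
3 | (1E,5S)-5-(3,4-dimethoxyphenyl)-1-methoxy-5-(trimethylsilyloxy)pent-1-en-3-one | CO/C=C/C(=O)C[C@H](O[Si](C)(C)C)c1ccc(OC)c(OC)c1 | intermediate (not isolated)
4 | (2S)-2-(3,4-dimethoxyphenyl)-2,3-dihydro-4H-pyran-4-one | COc1ccc([C@@H]2CC(=O)C=CO2)cc1OC | intermediate
5 | (2S)-5-bromo-2-(3,4-dimethoxyphenyl)-2,3-dihydro-4H-pyran-4-one | COc1ccc([C@@H]2CC(=O)C(Br)=CO2)cc1OC | intermediate
6 | methyl methoxyacetate | COCC(=O)OC | starting material
7 | methyl 2-methoxy-3-oxobutanoate (racemic, enolisable) | COC(C(C)=O)C(=O)OC | intermediate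
8 | methyl 2-methoxy-3-(trimethylsilyloxy)but-2-enoate (E/Z mixture, both serve) | COC(=O)C(OC)=C(C)O[Si](C)(C)C | intermediate
9 | (1E)-1,2-dimethoxy-1,3-bis(trimethylsilyloxy)buta-1,3-diene (drawn as 1E; the geometry is lost when C5 becomes sp2) | C=C(O[Si](C)(C)C)/C(OC)=C(/OC)O[Si](C)(C)C | intermediate
10 | (2S)-4a-bromo-2-(3,4-dimethoxyphenyl)-5,6-dimethoxy-5,7-bis(trimethylsilyloxy)-2,3,4a,5,8,8a-hexahydro-4H-chromen-4-one (diastereomer mixture at C4a, C5 and C8a; only C2 defined) | COc1ccc([C@@H]2CC(=O)C3(Br)C(OC)(O[Si](C)(C)C)C(OC)=C(O[Si](C)(C)C)CC3O2)cc1OC | intermediate (not isolated)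
11 | (2S)-2-(3,4-dimethoxyphenyl)-6-methoxy-5,7-bis(trimethylsilyloxy)-2,3-dihydro-4H-chromen-4-one | COc1ccc([C@@H]2CC(=O)c3c(cc(O[Si](C)(C)C)c(OC)c3O[Si](C)(C)C)O2)cc1OC | intermediate (not isolated)
12 | (2S)-2-(3,4-dimethoxyphenyl)-5,7-dihydroxy-6-methoxy-2,3-dihydro-4H-chromen-4-one | COc1ccc([C@@H]2CC(=O)c3c(cc(O)c(OC)c3O)O2)cc1OC | intermediate
13 | (2S,4S)-2-(3,4-dimethoxyphenyl)-6-methoxy-3,4-dihydro-2H-chromene-4,5,7-triol (2,4-cis) | COc1ccc([C@@H]2C[C@H](O)c3c(O)c(OC)c(O)cc3O2)cc1OC | intermediate
14 | (2S,4S)-2-(3,4-dimethoxyphenyl)-5,6,7-trimethoxy-3,4-dihydro-2H-chromen-4-ol (2,4-cis) | COc1ccc([C@@H]2C[C@H](O)c3c(OC)c(OC)c(OC)cc3O2)cc1OC | intermediate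
15 | (2S)-2-(3,4-dimethoxyphenyl)-5,6,7-trimethoxy-2,3-dihydro-4H-chromen-4-one, (2S)-5,6,7,3',4'-pentamethoxyflavanone | COc1ccc([C@@H]2CC(=O)c3c(cc(OC)c(OC)c3OC)O2)cc1OC | target

## Step count and risks

Total steps: 9. Longest linear sequence: 7 steps (steps 3, 4, 5, 6, 7, 8, 9, from methyl methoxyacetate 6); the other branch (steps 1, 2) joins at step 6.

Three steps most likely to fail:

1. Step 6 (proposed new method).
   - The push–pull C4a=C8a bond may not react, or the sequence may stop at the open-chain Michael adduct without closure of the C4a–C5 bond.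
   - During aromatisation the ring-C oxygen may ionise from C8a and positive bromine be transferred to excess diene instead of HBr being lost.
   - The Lewis acid may ionise the benzylic C2–O1 bond and erode the enantiomeric purity.
   - Partition of the C5 ketal between loss of methanol and loss of silanol is harmless, since both channels converge after step 8.
   - Fallback (known chemistry, leaves the benzannulation): it sets out from 1 and returns at 15. Commercial 1-(6-hydroxy-2,3,4-trimethoxyphenyl)ethanone is C-carboxylated (LiN(SiMe3)2, di-tert-butyl dicarbonate, THF) to tert-butyl 3-(6-hydroxy-2,3,4-trimethoxyphenyl)-3-oxopropanoate F1. Knoevenagel condensation of this ester with 1 (piperidinium acetate, toluene, 4 Å molecular sieves) should give tert-butyl 2-[(3,4-dimethoxyphenyl)methylidene]-3-(6-hydroxy-2,3,4-trimethoxyphenyl)-3-oxopropanoate F2. Enantioselective intramolecular oxa-Michael addition closes ring C to tert-butyl (2S)-2-(3,4-dimethoxyphenyl)-5,6,7-trimethoxy-4-oxo-3,4-dihydro-2H-chromene-3-carboxylate F3. The catalyst is the bifunctional cinchona thiourea N-[3,5-bis(trifluoromethyl)phenyl]-N′-[(8α,9S)-6′-methoxycinchonan-9-yl]thiourea or its quinidine-derived pseudoenantiomer, whichever leads to the 2S series, in toluene at −25 °C. p-Toluenesulfonic acid in toluene at 80 °C then removes the ester as 2-methylpropene and CO2 and returns to the route at 15.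

2. Step 7.
   - Hydride addition to the hydrogen-bonded carbonyl, further deactivated once the C7 phenol is ionised, may be slow.
   - The electron-rich benzylic alcohol may ionise at C4 on work-up (dehydration to the flavene, or quinone-methide formation).
   - Fallback: from 12 directly to 15 by Purdie methylation (MeI, Ag2O, DMF, rt, dark). This is a carbonate-free O-alkylation that also takes hydrogen-bonded phenols, it omits the redox detour, and it makes no new compound.

3. Step 1.
   - Turnover may be slow and facial selectivity eroded with the electron-rich, weakly electrophilic aldehyde.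
   - Partial racemisation through the p-alkoxybenzylic cation is possible during the acid cyclisation.
   - Fallback: it sets out from 1 and returns at 4. Reagent-controlled boron aldol addition of (E)-4-methoxybut-3-en-2-one (B-chlorodiisopinocampheylborane, Ipc2BCl, of the antipode that gives the 5S adduct, Et3N, Et2O, −78 °C; H2O2 work-up) should give (1E,5S)-5-(3,4-dimethoxyphenyl)-5-hydroxy-1-methoxypent-1-en-3-one F4, whose enantiomeric purity can be raised by crystallisation. Pyridinium p-toluenesulfonate (or CF3CO2H at 0 °C) then closes this adduct to 4 with loss of methanol.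

## Further compounds

F1 | step 6 | tert-butyl 3-(6-hydroxy-2,3,4-trimethoxyphenyl)-3-oxopropanoate | CC(C)(C)OC(=O)CC(=O)c1c(O)cc(OC)c(OC)c1OC
F2 | step 6 | tert-butyl 2-[(3,4-dimethoxyphenyl)methylidene]-3-(6-hydroxy-2,3,4-trimethoxyphenyl)-3-oxopropanoate (E/Z mixture) | COc1ccc(C=C(C(=O)OC(C)(C)C)C(=O)c2c(O)cc(OC)c(OC)c2OC)cc1OC
F3 | step 6 | tert-butyl (2S)-2-(3,4-dimethoxyphenyl)-5,6,7-trimethoxy-4-oxo-3,4-dihydro-2H-chromene-3-carboxylate (C3 epimers and enol form) | COc1ccc([C@@H]2C(C(=O)OC(C)(C)C)C(=O)c3c(cc(OC)c(OC)c3OC)O2)cc1OC
F0 | step 7 | none | none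
F4 | step 1 | (1E,5S)-5-(3,4-dimethoxyphenyl)-5-hydroxy-1-methoxypent-1-en-3-one | CO/C=C/C(=O)C[C@H](O)c1ccc(OC)c(OC)c1
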